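We ask how much ring the autumn flask holds at 2.0 d, and which move adds most.

| flask | starting material | protic impurity | temperature | remark | time |
|---|---|---|---|---|---|
| autumn | 0.29 M | 5.8 mM | 40 °C | the very flask that is asked about, followed so far |  |
| dusk | 0.43 M | 5.8 mM | 46 °C | run made earlier |  |
| flask | 0.29 M | 5.80 mM | 40 °C |  | 2.0 d |

- autumn (time / h: ring / %): 4.00: 44; 8.00: 45; 12.0: 44; 15.0: 42; 20.0: 43; 25.0: 42; 30.0: 46
- dusk (time / min: ring / %): 5.00: 19; 8.00: 23; 12.0: 31; 15.0: 32; 25.0: 44; 40.0: 45; 60.0: 49

(scatter of a reading: 2 percentage points)

- ash: at 2.0 d take out 90% of the ring then present, then wait 25 h
- birch: at 2.0 d raise the temperature by 20 K, then wait 25 h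
- alder: at 2.0 d add starting material, 50.0% of the amount charged, then wait 25 h
- elm: change nothing and wait 25 h more

* ring, in percent of the starting material first charged, at 2.0 d
* what to do for the largest gain in ring; "none" if nothing gains more than 2 percentage points (ash / birch / alder / elm / none)
* ring present, with what was taken out counted in, in percent of the starting material first charged, after birch
* ring present, with what was taken out counted in, in percent of the starting material first charged, after elm

- ring that was removed still counts
- additions bring no volume worth counting

Set the autumn run beside the dusk run, which looks nearly the same but is hotter and richer in starting material. Autumn is already flat at its first reading, with a mean of 43.7%. Dusk climbs for minutes, and its last two readings average 47.0%. We read both levels as balances of two opposed rates, which is thermodynamic rather than kinetic control. Dividing ring at the level by what is not ring gives 0.777 for autumn. This plateau ratio, ring over what is not ring at the level, has no time in it; at a balance the two opposed rates are equal, and on our reading the ratio stands for a forward rate constant over a backward one. Dusk reads 0.887, but the two levels differ by 3.3 percentage points against a scatter of 2 points, and the two runs differ in starting material as well as temperature, so the slope with temperature is poorly read.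

Our own reckoning follows. Elm should leave ring at 43.7%, which is also our figure for now. After ash, what stays divides again at the same ratio, a gain of 22 points. Alder brings new material to divide, a gain of 22 points, so these two tie. Stretching the slope to birch gives a ratio of 1.19, or ring at 54.3%, a gain of 11 points, smaller than the other two.

The forecast gives 43.7% now, 43.7% after elm and, a little above our figure, 56% after birch, and it picks ash in “a virtual tie, marginally best”.

The flask gives 42.6% now, 42.6% after elm and 72.4% after birch. The best move is birch, gaining 30 points, against 23 points for alder and 20 points for ash.

    ring ⇌ isomer of the product (K = 1.10, k = 7.00 × 10⁻⁴ s⁻¹, Ea = 96.0 kJ mol⁻¹, ΔH = −67.0 kJ mol⁻¹)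
    starting material + protic impurity → quenched substrate (k = 0.0250 L mol⁻¹ s⁻¹, Ea = 53.0 kJ mol⁻¹)
    starting material + open dimer → open trimer (k = 0.00360 L mol⁻¹ s⁻¹, Ea = 76.0 kJ mol⁻¹)
    2 starting material → open dimer (k = 1.00 × 10⁻⁴ L mol⁻¹ s⁻¹, Ea = 70.0 kJ mol⁻¹)
    starting material → ring (k = 4.00 × 10⁻⁴ s⁻¹, Ea = 94.0 kJ mol⁻¹)
    (constants at 40 °C)

Free starting material stands at 0% by 48.0 h, and ring at 42.6% faces isomer of the product at 46.8%, with open trimer, open dimer and quenched substrate holding the remainder, so our 0.777 counts those beside the isomer. With the conversion of ring into isomer of the product removed, ring at 2.0 d goes from 42.6% to 89.4%. Without the way back from the isomer, birch gains 0 points, so heat pays by returning isomer to ring. Ring going to isomer of the product releases 67.0 kJ mol⁻¹, against 18.4 kJ mol⁻¹ read from our two levels.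

Take the same flask run at 55 °C. Scaling our plateau ratio with that heat gives 2.52, which means ring at 71.6%. The computed flask holds 68.9%.

The numbers in the tables were generated by integration on assumed constants; noise was put on by code.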